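I wanted the most target from one charge in four set-ups, and substrate destroys target as it forms.

all flasks: free catalyst 22 mM

| charge | substrate | reagent | time | remark |
|---|---|---|---|---|
| winter | 0.14 M (fed, over 1.60 min) | 0.154 M | 2.0 min | all but substrate at the start; substrate goes in evenly over 1.60 min, the run ends at 2.0 min |
| noon | 0.14 M | 0.154 M |  | a single well-mixed tank run continuously and read at steady state, 2.0 min in it on average |
| dusk | 0.14 M | 0.154 M | 2.0 min | everything together in a closed stirred flask, run for 2.0 min |
| midnight | 0.14 M | 0.154 M (fed, over 1.60 min) | 2.0 min | a stirred flask in which reagent is dosed at a steady rate over 1.60 min without added volume, worked up at 2.0 min |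

    reagent + free catalyst ⇌ catalyst intermediate A (K1 = 110 M⁻¹, k1 = 3.4 M⁻¹ s⁻¹)
    catalyst intermediate B → free catalyst + target (k2 = 2.6 s⁻¹)
    substrate + target → side product (k3 = 2.8 M⁻¹ s⁻¹)
    substrate + catalyst intermediate A → catalyst intermediate B (k4 = 4.9 M⁻¹ s⁻¹)

- a species is counted by the substrate in it: one side product counts as two
- the stated concentrations are those of everything mixed, before any reaction; amounts are the same in each set-up
- the feed brings no volume worth counting
- run time (winter): 2.0 min

1. the set-up with the highest amount of target at the outlet or at the end, in percent of the substrate put in ("none" if the first two lie within 2 percentage points) (winter / noon / dusk / midnight / none)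
2. amount of target at the outlet or at the end, in percent of the substrate put in, winter
3. amount of target at the outlet or at the end, in percent of the substrate put in, noon
4. amount of target at the outlet or at the end, in percent of the substrate put in, dusk
5. amount of target at the outlet or at the end, in percent of the substrate put in, midnight

I counted turnovers. Each substrate molecule is taken either by catalyst intermediate A, which leads to target through catalyst intermediate B, or by target, which gives side product. Both paths are first order in substrate, so target stops gaining where their rates match, whatever the substrate level.

I went through the given numbers first. In this balance the target level goes in direct proportion to the constant of substrate with catalyst intermediate A and to the catalyst charge, and in inverse proportion to the constant of substrate with target and to the substrate charge, so I needed these numbers well. The last step's constant gives catalyst intermediate B a half-life of 0.267 s, and that species has one exit, so each catalyst intermediate B goes on to target. The equilibrium constant times the reagent charge is 17, which loads 94.4% of the catalyst at equilibrium, and a value lower by a factor of 2 still loads 89.5%, so a rough value served. I then compared the reloading rate with the demand on the catalyst.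

Winter feed demand: 0.0663 s⁻¹
Reloading by reagent at its charge: 0.524 s⁻¹
Dusk unloading by substrate at its charge: 0.686 s⁻¹

Winter's demand is lower than the reloading, while dusk's early unloading is higher, so I expected winter to stay better loaded.

Then came the numbers themselves, for fully loaded catalyst:

Turnovers of target held, S (the selectivity factor): 4.9 M⁻¹ s⁻¹ / 2.8 M⁻¹ s⁻¹ = 1.75
Turnovers asked, N: 0.14 M / 22 mM = 6.36
Turnover ceiling, h = S / N: 27.5%

The turnover ceiling is the target level, in percent of the substrate charge, at which gain and loss balance. My own reckoning committed to winter, below h, and put no figure of my own on any set-up.

The forecast gave 21% for winter, 16.4% for noon, 17% for dusk and 15.5% for midnight, naming winter as the case that “keeps substrate scarce while the catalyst sits loaded as intermediate A”.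

The flask gave 19.9% in winter, 14.4% at noon, 15.8% at dusk and 11.3% at midnight, so winter led. Substrate in winter peaked at 0.0118 M, lower than the 0.140 M at midnight. Winter reached 0.723 of h. For the winter flask charged with 0.084 M of substrate, h is 45.8%, and the same fraction of it gives 33.1%; that flask gave 31.7%.

All constants were set for the occasion; the run is a simulation.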